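**Retrosynthetic overview**
- Locants: C1 (bears =CH2), C2=C3, C4, C5 (CH3), C6, C7 (OAc), C8=C9 (CH3), C10 and C11 run round the eleven-membered ring. C12, C13 and C14 (CH3) complete the cyclopentane. C15 (OAc) and C16 (OH) complete the cyclohexene. β is the face of the C14 methyl group.
- Last ring: the eleven-membered ring is closed at C3–C4 by a Pd-catalysed, strain-releasing opening of a 1-alkenyl-3-methylcyclobutanol tethered to an (E)-chlorodiene. The liberated C7 ketone is then reduced and acetylated.
- Enabling feature: in the eleven-membered ring the run C7(O)–C6H2–C5H(CH3)–C4H2 lies between sp2 C8 of the cyclohexene and sp2 C3 of the diene. It is therefore a ring-opened 3-methylcyclobutanol with C7 as carbinol carbon and C5 on its local mirror plane. Achiral 3-methylcyclobutanone supplies C4–C7, and C5 arises by desymmetrisation.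
- Hydrindane: the cyclopentane (bond C10–C11) comes from a thermal type-I ene reaction of a 4,4-disubstituted cyclohexenone, which also places the C1 isopropenyl unit on the concave face. The cyclohexenone (C9=C10) comes from an aldol condensation.
- All ten carbons of geraniol become C1, =CH2, C2, C10–C15 and the C14 methyl. Ring order: cyclohexene, then cyclopentane, then the eleven-membered ring.

Key step: step 17

Remark: 3-methylcyclobutanone, butan-2-one and geraniol are taken as commercial. TES = triethylsilyl. TBS = tert-butyldimethylsilyl. MABR = methylaluminium bis(4-bromo-2,6-di-tert-butylphenoxide). Palladium intermediates are drawn without the ligand.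

**Step 1**
Reactants: 1 geraniol
Product: 2 (2S,3S)-2,3-epoxygeraniol
Conditions: Ti(OiPr)4 (5 mol %), L-(+)-diethyl tartrate (6 mol %), t-BuOOH, 4 Å MS, CH2Cl2, −20 °C
Reagents that add atoms: tert-butyl hydroperoxide CC(C)(C)OO
Why: Katsuki–Sharpless asymmetric epoxidation; the allylic alcohol binds to the titanium tartrate complex, L-(+)-tartrate directs oxygen to the face that gives the (2S,3S)-epoxide, and the remote trisubstituted alkene is not touched.

**Step 2**
Reactants: 2 (2S,3S)-2,3-epoxygeraniol
Product: 3 (2S,3S)-2,3-epoxygeranyl triethylsilyl ether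
Conditions: Et3SiCl, imidazole, CH2Cl2, 0 °C
Reagents that add atoms: chlorotriethylsilane CC[Si](Cl)(CC)CC
Why: Imidazole-promoted silylation of a primary alcohol, needed because the next step migrates the CH2OSi group.

**Step 3**
Reactants: 3 (2S,3S)-2,3-epoxygeranyl triethylsilyl ether
Product: 4 (S)-2,6-dimethyl-2-[(triethylsilyloxy)methyl]hept-5-enal
Conditions: MABR (20 mol %), CH2Cl2, −78 to −40 °C
Reagents that add atoms: none
Why: MABR-promoted rearrangement of an epoxy silyl ether to a β-silyloxy aldehyde (semipinacol type); the bulky Lewis acid opens the epoxide at the tertiary carbon and CH2OSiEt3 migrates anti to the leaving oxygen, so the epoxide configuration passes with inversion into the quaternary centre C14.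

**Step 4**
Reactants: 4 (S)-2,6-dimethyl-2-[(triethylsilyloxy)methyl]hept-5-enal; 5 butan-2-one
Product: 6 (5S,6S)-5-hydroxy-6,10-dimethyl-6-[(triethylsilyloxy)methyl]undec-9-en-3-one
Conditions: D-proline (30 mol %), DMSO/butan-2-one 4:1, rt
Reagents that add atoms: none
Why: Proline-catalysed direct aldol reaction; the less substituted enamine of butan-2-one adds to the non-enolisable α-quaternary aldehyde, and D-proline (catalyst control through the hydrogen-bonded enamine transition state) sets C15.

**Step 5**
Reactants: 6 (5S,6S)-5-hydroxy-6,10-dimethyl-6-[(triethylsilyloxy)methyl]undec-9-en-3-one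
Product: 7 (5S,6S)-6,10-dimethyl-5-(triethylsilyloxy)-6-[(triethylsilyloxy)methyl]undec-9-en-3-one
Conditions: Et3SiOTf, 2,6-lutidine, CH2Cl2, −78 °C
Reagents that add atoms: triethylsilyl triflate CC[Si](CC)(CC)OS(=O)(=O)C(F)(F)F
Why: Silyl triflate silylation of a hindered secondary alcohol under non-nucleophilic base, cold enough to avoid retro-aldol cleavage or β-elimination.

**Step 6**
Reactants: 7 (5S,6S)-6,10-dimethyl-5-(triethylsilyloxy)-6-[(triethylsilyloxy)methyl]undec-9-en-3-one
Product: 8 (2R,3S)-2-methyl-2-(4-methylpent-3-enyl)-5-oxo-3-(triethylsilyloxy)heptanal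
Conditions: (COCl)2, DMSO, CH2Cl2, −78 to −40 °C; Et3N, −78 °C to rt
Reagents that add atoms: none
Why: Swern oxidation applied directly to the silyl ether; primary triethylsilyl ethers are cleaved and oxidised by the chlorosulfonium salt while the hindered secondary one stays, which saves a deprotection step.

**Step 7**
Reactants: 8 (2R,3S)-2-methyl-2-(4-methylpent-3-enyl)-5-oxo-3-(triethylsilyloxy)heptanal
Product: 9 (4S,5S)-2,4-dimethyl-4-(4-methylpent-3-enyl)-5-(triethylsilyloxy)cyclohex-2-en-1-one
Conditions: piperidine (20 mol %), AcOH (20 mol %), 4 Å MS, toluene, 70 °C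
Reagents that add atoms: none
Why: Intramolecular aldol condensation; only the ethyl-side enol can reach the non-enolisable aldehyde through a six-membered transition state (the other α-carbon would close a four-membered ring), and loss of water gives the C9=C10 enone without forming a new stereocentre.

**Step 8**
Reactants: 9 (4S,5S)-2,4-dimethyl-4-(4-methylpent-3-enyl)-5-(triethylsilyloxy)cyclohex-2-en-1-one
Product: 10 (4S,5R,6S)-6-hydroxy-2,4-dimethyl-4-(4-methylpent-3-enyl)-5-(triethylsilyloxy)cyclohex-2-en-1-one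
Conditions: LDA, THF, −78 °C; 2-(phenylsulfonyl)-3-phenyloxaziridine, −78 °C
Reagents that add atoms: 2-(phenylsulfonyl)-3-phenyloxaziridine O=S(=O)(N1OC1c1ccccc1)c1ccccc1
Why: Davis oxidation of the cross-conjugated α′ lithium enolate, the only enolate available; the oxaziridine approaches anti to the neighbouring C15 silyloxy group and should give the trans 15β,16α arrangement.

**Step 9**
Reactants: 10 (4S,5R,6S)-6-hydroxy-2,4-dimethyl-4-(4-methylpent-3-enyl)-5-(triethylsilyloxy)cyclohex-2-en-1-one
Product: 11 (4S,5R,6S)-6-(tert-butyldimethylsilyloxy)-2,4-dimethyl-4-(4-methylpent-3-enyl)-5-(triethylsilyloxy)cyclohex-2-en-1-one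
Conditions: t-BuMe2SiOTf, 2,6-lutidine, CH2Cl2, 0 °C
Reagents that add atoms: tert-butyldimethylsilyl triflate CC(C)(C)[Si](C)(C)OS(=O)(=O)C(F)(F)F
Why: Silyl triflate silylation; the more robust TBS group on O16 is orthogonal to TES on O15, so O16 can be freed last.

**Step 10**
Reactants: 11 (4S,5R,6S)-6-(tert-butyldimethylsilyloxy)-2,4-dimethyl-4-(4-methylpent-3-enyl)-5-(triethylsilyloxy)cyclohex-2-en-1-one
Product: 12 isopropenyl cis-hydrindanone (C8 ketone; 9β-CH3; 10β-H; 11β-H and 11α-isopropenyl; 14β-CH3; 15β-OTES; 16α-OTBS)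
Conditions: toluene (0.02 M), BHT (cat.), sealed silylated tube, 240 °C
Reagents that add atoms: none
Why: Thermal intramolecular type-I Alder-ene reaction of a 1,6-diene with an enone enophile; the three-atom tether forces C11 onto C10 from the side-chain face (cis fusion), and the concerted transfer of a methyl hydrogen to C9 is possible only when C1 lies over C9, which puts the new isopropenyl group cis to C9 on the concave face.

**Step 11**
Reactants: 12 isopropenyl cis-hydrindanone
Product: 13 allylic chloride (C1(=CH2)–C2H2Cl; otherwise as 12)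
Conditions: aq NaOCl, CeCl3·7H2O, CH2Cl2/H2O, 0 °C
Reagents that add atoms: sodium hypochlorite [Na+].[O-]Cl
Why: Ene-type allylic chlorination of an isopropenyl group by a hypochlorous acid equivalent; this is the only C=C bond in the molecule.

**Step 12**
Reactants: 13 allylic chloride
Product: 14 enal (C1(=CH2)–C2HO; otherwise as 12)
Conditions: N-methylmorpholine N-oxide, KI (10 mol %), 4 Å MS, MeCN, 40 °C
Reagents that add atoms: N-methylmorpholine N-oxide C[N+]1([O-])CCOCC1
Why: Kornblum-type N-oxide oxidation of an allylic halide; the N-oxide oxygen displaces the halide and loss of N-methylmorpholine gives the aldehyde.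

**Step 13**
Reactants: 14 enal
Product: 15 (E)-chlorodiene ketone (C1(=CH2)–C2H=C3HCl; otherwise as 12)
Conditions: CrCl2, CHCl3, THF, 65 °C
Reagents that add atoms: chloroform ClC(Cl)Cl
Why: Takai–Utimoto olefination; the geminal dichromium reagent reacts with the aldehyde and not with the hindered ketone, and it gives the (E)-chloroalkene.

**Step 14**
Reactants: 15 (E)-chlorodiene ketone
Product: 16 C8 enol triflate (C8(OTf)=C9; 10β-H; 11β-H; 14β-CH3; 15β-OTES; 16α-OTBS)
Conditions: KHMDS, THF, −78 to −40 °C; N-(5-chloro-2-pyridyl)bis(trifluoromethanesulfonimide), −78 °C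
Reagents that add atoms: Comins' reagent FC(F)(F)S(=O)(=O)N(c1ccc(Cl)cn1)S(=O)(=O)C(F)(F)F
Why: Regioselective enolisation and O-sulfonylation with Comins' reagent; in the chair with both silyloxy groups axial, H-9 is axial and aligned with the carbonyl π system while H-16 is equatorial, so the C8=C9 enolate should form and C9 ceases to be a stereocentre.

**Step 15**
Reactants: 16 C8 enol triflate
Product: 17 C8 trimethylstannane (otherwise as 16)
Conditions: (Me3Sn)2, Pd(PPh3)4 (5 mol %), LiCl, THF, 65 °C
Reagents that add atoms: hexamethylditin C[Sn](C)(C)[Sn](C)(C)C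
Why: Stille-type palladium-catalysed stannylation of an enol triflate; the alkenyl chloride does not add oxidatively to Pd(PPh3)4 under these conditions.

**Step 16**
Reactants: 17 C8 trimethylstannane; 18 3-methylcyclobutanone
Product: 20 tertiary cyclobutanol (C8 bears a 1-hydroxy-3-methylcyclobutyl group with OH cis to CH3; otherwise as 16), via C8 alkenyllithium 19 (not isolated)
Conditions: MeLi, THF, −78 °C; then 18, −78 °C
Reagents that add atoms: none
Why: Tin–lithium exchange followed by 1,2-addition of the alkenyllithium to a strained and very electrophilic ketone; attack anti to the ring methyl gives OH cis to CH3, and this centre becomes sp2 in the next step, so either carbinol epimer is usable.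

**Step 17**
Reactants: 20 tertiary cyclobutanol
Product: 23 (5S)-macrocyclic enone (C7 ketone; E-C2=C3; 15β-OTES; 16α-OTBS), via oxapalladacycle 21 (not isolated), via carbapalladacycle 22 (not isolated)
Conditions: Pd(OAc)2 (10 mol %), Josiphos ligand 1-[2-(dicyclohexylphosphino)ferrocenyl]ethyldi-tert-butylphosphine (12 mol %) of the enantiomeric series that gives (5S)-enone 23, Cs2CO3, toluene, 90 °C, 20 added by syringe pump to 1 mM
Reagents that add atoms: none
Why: Proposed new method: Pd(0) inserts into the C3–Cl bond with retention, Cs2CO3 turns the C7 hydroxyl into a Pd(II) alkoxide (ten-membered 21), strain-driven β-carbon elimination (about 26 kcal/mol released) cuts one C7–CH2 bond of the cyclobutane to give the C7 enone and the primary C4–Pd alkyl 22, and C(sp3)–C(sp2) reductive elimination forms C3–C4. The closest known reaction type is the intermolecular Pd-catalysed arylation and vinylation of tert-cyclobutanols by enantioselective C–C cleavage with chiral ferrocenyl phosphines, and what is new is its use on a tethered alkenyl halide to close a macrocycle. The eleven-membered ring is closed by ring contraction of the twelve-membered palladacycle 22 in the reductive elimination, so once the alkoxide is bound no free chain end has to find its partner. The only new stereocentre, C5, lies on the local mirror plane of the cyclobutanol and is set by which of the two diastereotopic ring bonds becomes syn-coplanar with Pd–O, a choice controlled by the chiral ligand (both enantiomers are available) and reinforced by the rigid hydrindane tether that holds palladium under the concave face. The E geometry of C2=C3 is carried over from 20, and the geometry of C8=C9 is fixed by the six-membered ring. The step needs ring C–C cleavage over C7–C8 cleavage (secured by ring strain), reductive elimination over β-hydride loss from C5–H (secured by the bulky electron-rich bisphosphine and the alkenyl group already on palladium) and cyclisation over oligomerisation (secured by slow addition and by the 11α side chain, which points from the concave face towards C8).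

**Step 18**
Reactants: 23 (5S)-macrocyclic enone
Product: 25 (5S,7S)-7,15-diol 16-TBS ether, via (5S,7S)-allylic alcohol 24 (not isolated)
Conditions: (R)-Me-CBS oxazaborolidine (30 mol %), catecholborane, toluene, −78 °C; then PPTS (cat.), MeOH, 0 °C
Reagents that add atoms: none
Why: Corey–Bakshi–Shibata reduction; the (R)-catalyst distinguishes the large tetrasubstituted alkenyl group from the CH2 group and should deliver hydride to give (7S), catecholborane at low temperature spares the diene, and mild acid methanolysis then removes only the TES ether.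

**Step 19**
Reactants: 25 (5S,7S)-7,15-diol 16-TBS ether
Product: 26 7,15-diacetate 16-TBS ether
Conditions: Ac2O, DMAP (cat.), pyridine, rt
Reagents that add atoms: acetic anhydride CC(=O)OC(C)=O
Why: DMAP-catalysed acetylation of both free secondary alcohols in one operation, with O16 still masked.

**Step 20**
Reactants: 26 7,15-diacetate 16-TBS ether
Product: 27 CNP0323842.1 (target)
Conditions: HF·pyridine, pyridine, THF, 0 °C to rt
Reagents that add atoms: none
Why: Fluoride desilylation in an acidic buffered medium, which frees O16 without generating an alkoxide and so avoids 15→16 acetyl migration.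

**Compound list**
1 | geraniol | CC(C)=CCC/C(C)=C/CO | starting material
2 | (2S,3S)-2,3-epoxygeraniol | CC(C)=CCC[C@]1(C)O[C@H]1CO | intermediate
3 | (2S,3S)-2,3-epoxygeranyl triethylsilyl ether | CC(C)=CCC[C@]1(C)O[C@H]1CO[Si](CC)(CC)CC | intermediate
4 | (S)-2,6-dimethyl-2-[(triethylsilyloxy)methyl]hept-5-enal | CC(C)=CCC[C@](CO[Si](CC)(CC)CC)(C)C=O | intermediate
5 | butan-2-one | CCC(C)=O | starting material
6 | (5S,6S)-5-hydroxy-6,10-dimethyl-6-[(triethylsilyloxy)methyl]undec-9-en-3-one | CC(C)=CCC[C@](CO[Si](CC)(CC)CC)(C)[C@@H](O)CC(=O)CC | intermediate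
7 | (5S,6S)-6,10-dimethyl-5-(triethylsilyloxy)-6-[(triethylsilyloxy)methyl]undec-9-en-3-one | CC(C)=CCC[C@](CO[Si](CC)(CC)CC)(C)[C@@H](O[Si](CC)(CC)CC)CC(=O)CC | intermediate
8 | (2R,3S)-2-methyl-2-(4-methylpent-3-enyl)-5-oxo-3-(triethylsilyloxy)heptanal | CC(C)=CCC[C@](C=O)(C)[C@@H](O[Si](CC)(CC)CC)CC(=O)CC | intermediate
9 | (4S,5S)-2,4-dimethyl-4-(4-methylpent-3-enyl)-5-(triethylsilyloxy)cyclohex-2-en-1-one | CC(C)=CCC[C@@]1(C)C=C(C)C(=O)C[C@@H]1O[Si](CC)(CC)CC | intermediate
10 | (4S,5R,6S)-6-hydroxy-2,4-dimethyl-4-(4-methylpent-3-enyl)-5-(triethylsilyloxy)cyclohex-2-en-1-one | CC(C)=CCC[C@@]1(C)C=C(C)C(=O)[C@@H](O)[C@@H]1O[Si](CC)(CC)CC | intermediate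
11 | (4S,5R,6S)-6-(tert-butyldimethylsilyloxy)-2,4-dimethyl-4-(4-methylpent-3-enyl)-5-(triethylsilyloxy)cyclohex-2-en-1-one | CC(C)=CCC[C@@]1(C)C=C(C)C(=O)[C@@H](O[Si](C)(C)C(C)(C)C)[C@@H]1O[Si](CC)(CC)CC | intermediate
12 | isopropenyl cis-hydrindanone | CC(=C)[C@@H]1CC[C@]2(C)[C@@H](O[Si](CC)(CC)CC)[C@H](O[Si](C)(C)C(C)(C)C)C(=O)[C@@H](C)[C@H]12 | intermediate
13 | allylic chloride | ClCC(=C)[C@@H]1CC[C@]2(C)[C@@H](O[Si](CC)(CC)CC)[C@H](O[Si](C)(C)C(C)(C)C)C(=O)[C@@H](C)[C@H]12 | intermediate
14 | enal | O=CC(=C)[C@@H]1CC[C@]2(C)[C@@H](O[Si](CC)(CC)CC)[C@H](O[Si](C)(C)C(C)(C)C)C(=O)[C@@H](C)[C@H]12 | intermediate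
15 | (E)-chlorodiene ketone | Cl/C=C/C(=C)[C@@H]1CC[C@]2(C)[C@@H](O[Si](CC)(CC)CC)[C@H](O[Si](C)(C)C(C)(C)C)C(=O)[C@@H](C)[C@H]12 | intermediate
16 | C8 enol triflate | Cl/C=C/C(=C)[C@@H]1CC[C@]2(C)[C@@H](O[Si](CC)(CC)CC)[C@H](O[Si](C)(C)C(C)(C)C)C(OS(=O)(=O)C(F)(F)F)=C(C)[C@H]12 | intermediate
17 | C8 trimethylstannane | Cl/C=C/C(=C)[C@@H]1CC[C@]2(C)[C@@H](O[Si](CC)(CC)CC)[C@H](O[Si](C)(C)C(C)(C)C)C([Sn](C)(C)C)=C(C)[C@H]12 | intermediate
18 | 3-methylcyclobutanone | CC1CC(=O)C1 | starting material
19 | C8 alkenyllithium | Cl/C=C/C(=C)[C@@H]1CC[C@]2(C)[C@@H](O[Si](CC)(CC)CC)[C@H](O[Si](C)(C)C(C)(C)C)C([Li])=C(C)[C@H]12 | intermediate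
20 | tertiary cyclobutanol (OH cis to CH3) | Cl/C=C/C(=C)[C@@H]1CC[C@]2(C)[C@@H](O[Si](CC)(CC)CC)[C@H](O[Si](C)(C)C(C)(C)C)C(=C(C)[C@H]12)[C@]3(O)C[C@@H](C)C3 | intermediate
21 | oxapalladacycle (ten-membered, ligand omitted) | C=C1/C=C/[Pd]O[C@]2(C[C@@H](C)C2)C3=C(C)[C@@H]4[C@H]1CC[C@]4(C)[C@@H](O[Si](CC)(CC)CC)[C@@H]3O[Si](C)(C)C(C)(C)C | intermediate
22 | carbapalladacycle (twelve-membered, ligand omitted) | C=C1/C=C/[Pd]C[C@H](C)CC(=O)C2=C(C)[C@@H]3[C@H]1CC[C@]3(C)[C@@H](O[Si](CC)(CC)CC)[C@@H]2O[Si](C)(C)C(C)(C)C | intermediate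
23 | (5S)-macrocyclic enone | C=C1/C=C/C[C@H](C)CC(=O)C2=C(C)[C@@H]3[C@H]1CC[C@]3(C)[C@@H](O[Si](CC)(CC)CC)[C@@H]2O[Si](C)(C)C(C)(C)C | intermediate
24 | (5S,7S)-allylic alcohol | C=C1/C=C/C[C@H](C)C[C@H](O)C2=C(C)[C@@H]3[C@H]1CC[C@]3(C)[C@@H](O[Si](CC)(CC)CC)[C@@H]2O[Si](C)(C)C(C)(C)C | intermediate
25 | (5S,7S)-7,15-diol 16-TBS ether | C=C1/C=C/C[C@H](C)C[C@H](O)C2=C(C)[C@@H]3[C@H]1CC[C@]3(C)[C@@H](O)[C@@H]2O[Si](C)(C)C(C)(C)C | intermediate
26 | 7,15-diacetate 16-TBS ether | C=C1/C=C/C[C@H](C)C[C@H](OC(C)=O)C2=C(C)[C@@H]3[C@H]1CC[C@]3(C)[C@@H](OC(C)=O)[C@@H]2O[Si](C)(C)C(C)(C)C | intermediate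
27 | CNP0323842.1 | C=C1/C=C/C[C@H](C)C[C@H](OC(C)=O)C2=C(C)[C@@H]3[C@H]1CC[C@]3(C)[C@@H](OC(C)=O)[C@@H]2O | target

**Summary**
Total step count: 20. Longest linear sequence: 20 steps, from geraniol.

**Steps most likely to fail**

Step 17. What may go wrong: β-hydride loss or protonolysis of the ring-opened alkylpalladium, oligomerisation instead of ring closure, or poor discrimination between the two diastereotopic cyclobutane bonds.

The fallback uses known chemistry. It sets out from ketone 18 and stannane 17 and comes back at macrocyclic enone 23.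
- A catalytic asymmetric Baeyer–Villiger oxidation of 18 (chiral phosphoric acid, aq H2O2) would give (R)-4-methyldihydrofuran-2(3H)-one F1, so that C5 is fixed before any coupling.
- Alkenyllithium 19 (from 17 and MeLi) would open F1 at −78 °C to the hydroxy enone F2.
- An Appel iodination (I2, PPh3, imidazole) would give the primary iodide F3.
- Zinc insertion (Zn, LiCl, THF) would give the alkylzinc iodide F4.
- An intramolecular Negishi coupling of F4 with the chlorodiene (Pd2(dba)3, RuPhos, high dilution) would close C3–C4 to 23.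

Step 10. What may go wrong: the ene reaction may need a temperature at which loss of a silyloxy group or other decomposition competes, or a non-concerted pathway may erode the configuration at C11.

The fallback sets out from enone 11 and comes back at hydrindanone 12.
- Irradiation (Pyrex filter, hexane) would bring about the intramolecular enone–olefin [2+2] photocycloaddition to the cyclobutane photoadduct F5. Its four-membered ring (C9, C10, C11, C1) enforces the same cis relations.
- Me3SiI with (Me3Si)2NH would open the acylcyclobutane bond C9–C1 to the tertiary iodide silyl enol ether F6.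
- DBU would remove HI to give the isopropenyl silyl enol ether F7.
- K2CO3 in MeOH would release ketone 12. A C9 epimer would converge at 16.

Step 14. What may go wrong: deprotonation at C16 instead of C9, followed by loss of the C15 silyloxy group.

The fallback sets out from ketone 15 and comes back at cyclobutanol 20, bypassing 16 and 17.
- Hydrazine hydrate with Et3N in EtOH would give the hydrazone F8.
- The Barton vinyl iodide synthesis (I2, tetramethylguanidine, THF) would give the C8 alkenyl iodide F9. The elimination needs an antiperiplanar axial hydrogen, which only C9 offers.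
- Iodine–magnesium exchange (i-PrMgCl·LiCl) and addition to 18 in the presence of LaCl3·2LiCl would give 20.

**Further compounds**
F1 | step 17 | (R)-4-methyldihydrofuran-2(3H)-one | O=C1C[C@@H](C)CO1
F2 | step 17 | hydroxy enone | Cl/C=C/C(=C)[C@@H]1CC[C@]2(C)[C@@H](O[Si](CC)(CC)CC)[C@H](O[Si](C)(C)C(C)(C)C)C(=C(C)[C@H]12)C(=O)C[C@@H](C)CO
F3 | step 17 | primary iodide | Cl/C=C/C(=C)[C@@H]1CC[C@]2(C)[C@@H](O[Si](CC)(CC)CC)[C@H](O[Si](C)(C)C(C)(C)C)C(=C(C)[C@H]12)C(=O)C[C@@H](C)CI
F4 | step 17 | alkylzinc iodide | Cl/C=C/C(=C)[C@@H]1CC[C@]2(C)[C@@H](O[Si](CC)(CC)CC)[C@H](O[Si](C)(C)C(C)(C)C)C(=C(C)[C@H]12)C(=O)C[C@@H](C)C[Zn]I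
F5 | step 10 | cyclobutane photoadduct | CC1(C)[C@@H]2CC[C@]3(C)[C@@H](O[Si](CC)(CC)CC)[C@H](O[Si](C)(C)C(C)(C)C)C(=O)[C@@]1(C)[C@H]23
F6 | step 10 | tertiary iodide silyl enol ether | CC(C)(I)[C@@H]1CC[C@]2(C)[C@@H](O[Si](CC)(CC)CC)[C@H](O[Si](C)(C)C(C)(C)C)C(O[Si](C)(C)C)=C(C)[C@H]12
F7 | step 10 | isopropenyl silyl enol ether | CC(=C)[C@@H]1CC[C@]2(C)[C@@H](O[Si](CC)(CC)CC)[C@H](O[Si](C)(C)C(C)(C)C)C(O[Si](C)(C)C)=C(C)[C@H]12
F8 | step 14 | hydrazone | Cl/C=C/C(=C)[C@@H]1CC[C@]2(C)[C@@H](O[Si](CC)(CC)CC)[C@H](O[Si](C)(C)C(C)(C)C)C(=NN)[C@@H](C)[C@H]12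
F9 | step 14 | C8 alkenyl iodide | Cl/C=C/C(=C)[C@@H]1CC[C@]2(C)[C@@H](O[Si](CC)(CC)CC)[C@H](O[Si](C)(C)C(C)(C)C)C(I)=C(C)[C@H]12
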